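Free catalyst and second catalyst leave their steps as they entered, so I held both at their charge, and in zeta I held reagent at its charge as well.

    starting material + free catalyst ⇌ free catalyst + intermediate (K1 = 1.0, k1 = 3.20 M⁻¹ min⁻¹)
    reagent + second catalyst + intermediate → second catalyst + target (k2 = 756 M⁻² min⁻¹)
    intermediate → side product (k3 = 0.0136 min⁻¹)
    target ⇌ isomer of the product (K4 = 2.39, k4 = 0.00129 min⁻¹)

| flask | starting material | reagent | free catalyst | second catalyst | time |
|---|---|---|---|---|---|
| zeta | 0.0060 M | 1.50 equiv | 5 mol% | 1 mol% | 8.0 h |
| gamma | 0.012 M | 1.50 equiv | 5 mol% | 1 mol% | 8.0 h |
| beta | 0.025 M | 1.50 equiv | 5 mol% | 1 mol% | 8.0 h |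
| delta | 0.050 M | 1.50 equiv | 5 mol% | 1 mol% | 8.0 h |

- "hardly changes" means that all values lie within two and a half points (for a concentration: within two and a half percent of the largest)
- run time (zeta): 8.0 h

- [intermediate] at the end for zeta, gamma, beta, delta, in this order
- how the row runs (falls, then rises / falls all the way / hardly changes / rises all the way / rises, then falls)

1. In zeta I treated starting material and intermediate as one pool. The pseudo-first-order forward constant was 9.60 × 10⁻⁴ min⁻¹, and the way back had 9.60 × 10⁻⁴ min⁻¹.

2. The intermediate left the pool by the side-product step and the step to target, with reagent and second catalyst at their charge, giving a loss constant of 0.0140 min⁻¹. This was larger than the forward constant, so in zeta I expected the intermediate to stay a small share of the pool.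

3. My first way froze the balance, with made equal to used. In zeta this gave intermediate over starting material of 0.0641.

4. The starting material then fell at 8.98 × 10⁻⁴ min⁻¹, which I carried as the pool constant, the first-order rate at which starting material and intermediate fall together. In zeta it left 65.0 % of the starting material at the end, so the frozen way gave 2.50 × 10⁻⁴ M of intermediate.

5. My second way let the balance drift. If the intermediate falls at the pool constant, its loss is offset by that fall, and the ratio in zeta became 0.0682. This gave 2.66 × 10⁻⁴ M of intermediate.

6. The two ways parted by 6.40 %, the second standing higher. The frozen way was the one that cheated, since it set made equal to used in a pool that was falling. Net made over used in zeta came to 0.936, not unity. I committed to the second way and stopped at zeta.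

7. The forecast gave 2.700 × 10⁻⁴ M, 6.600 × 10⁻⁴ M, 0.00102 M and 6.500 × 10⁻⁴ M, a row that rises, then falls. Its ground for the turn: “the intermediate has already passed its peak and the row turns down”.

8. The simulation gave 2.65 × 10⁻⁴ M, 6.56 × 10⁻⁴ M, 0.00100 M and 5.87 × 10⁻⁴ M, a row that rises, then falls, turning at 0.025 M, so the forecast stood on both counts.

In zeta, made over used read 0.937 at 8.00 h and starting material stood at 64.8 %, as the pool constant had it. For gamma, with forward constant 0.00192 min⁻¹ and loss constant 0.0152 min⁻¹, the pool constant came to 0.00171 min⁻¹. In gamma that left 44.1 % of starting material and 5.48 % of intermediate, against 44 % and 5.47 % in the flask. In delta, the side-product step had the largest single effect on the level of intermediate at the end: without it, the intermediate stood at 0.00211 M instead of 5.87 × 10⁻⁴ M.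

The numbers are made up; the result is computed.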